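**Retrosynthetic overview**
1. Target 25 ← one acid step removing three MOM acetals and one TBS ether from the 3-O-methylated flavonol 24; 3-OMe ← MeI on flavonol 23.
2. The pyranone (C ring) is the only ring made, and it is made last: Algar–Flynn–Oyamada oxidative cyclisation of 2'-hydroxychalcone 21.
3. Key C–C bond (future C2–C3): Claisen–Schmidt aldol condensation of A-ring acetophenone 9 with B-ring aldehyde 19.
4. 9 ← 2-methoxyresorcinol (MOM protection, Ir C–H borylation/oxidation to a symmetric phenol, benzylation, bromination, Br/Li exchange–acetylation, hydrogenolysis).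
5. 19 ← 3-bromo-4-hydroxybenzaldehyde (iodination, MOM, B-alkyl Suzuki at C–I, Stille prenylation at C–Br); the stereocentre comes from (R)-Roche ester via the (S)-alkene 13.

Assumption: common reagents (MOMCl, BnBr, B2pin2, the Weinreb amide, the prenylstannane and the like) are bought and listed as reagents, not as numbered compounds. MOM = methoxymethyl, TBS = tert-butyldimethylsilyl.

**A-ring acetophenone**

Step 1
Reactants: 1 2-methoxybenzene-1,3-diol
Product: 2 2-methoxy-1,3-bis(methoxymethoxy)benzene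
Conditions: MOMCl (2.5 equiv), i-Pr2NEt, CH2Cl2, 0 °C → rt
Reagents that add atoms: chloromethyl methyl ether COCCl
Why: Plain O-alkylation of both phenols gives base-stable acetals that can be removed at the end under mild acid (MOM protection).

Step 2
Reactants: 2 2-methoxy-1,3-bis(methoxymethoxy)benzene
Product: 4 4-methoxy-3,5-bis(methoxymethoxy)phenol, via arylboronic pinacol ester 3 (not isolated)
Conditions: B2pin2, [Ir(OMe)(cod)]2 (1.5 mol%), dtbpy (3 mol%), THF, 80 °C; then 30% H2O2, 2 M NaOH, 0 °C → rt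
Reagents that add atoms: hydrogen peroxide OO (phenol oxygen); bis(pinacolato)diboron CC1(C)OB(OC1(C)C)B1OC(C)(C)C(C)(C)O1 (boron only in 3)
Why: Sterically controlled Ir-catalysed C–H borylation takes the only C–H with no ortho substituent (C5), and boronate oxidation then gives the symmetric phenol.

Step 3
Reactants: 4 4-methoxy-3,5-bis(methoxymethoxy)phenol
Product: 5 5-(benzyloxy)-2-methoxy-1,3-bis(methoxymethoxy)benzene
Conditions: BnBr, K2CO3, DMF, rt
Reagents that add atoms: benzyl bromide BrCc1ccccc1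
Why: Williamson etherification marks the future ring-oxygen phenol with a group that can later be removed by hydrogenolysis without touching the MOM acetals.

Step 4
Reactants: 5 5-(benzyloxy)-2-methoxy-1,3-bis(methoxymethoxy)benzene
Product: 6 1-(benzyloxy)-2-bromo-4-methoxy-3,5-bis(methoxymethoxy)benzene
Conditions: NBS (1.0 equiv), MeCN, 0 °C
Reagents that add atoms: N-bromosuccinimide O=C1CCC(=O)N1Br
Why: Electrophilic aromatic bromination can only hit the two equivalent, strongly activated C–H positions, so one equivalent gives a single monobromide.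

Step 5
Reactants: 6 1-(benzyloxy)-2-bromo-4-methoxy-3,5-bis(methoxymethoxy)benzene
Product: 8 1-[2-(benzyloxy)-5-methoxy-4,6-bis(methoxymethoxy)phenyl]ethan-1-one, via aryllithium 7 (not isolated)
Conditions: n-BuLi (1.05 equiv), THF, −78 °C, 15 min; then MeC(O)N(OMe)Me, −78 → 0 °C; aq NH4Cl
Reagents that add atoms: N-methoxy-N-methylacetamide CC(=O)N(C)OC; n-butyllithium [Li]CCCC (lithium only in 7)
Why: Br/Li exchange at −78 °C is faster than any benzylic deprotonation, and the Weinreb amide acylation stops at the ketone through its stable chelated tetrahedral adduct.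

Step 6
Reactants: 8 1-[2-(benzyloxy)-5-methoxy-4,6-bis(methoxymethoxy)phenyl]ethan-1-one
Product: 9 1-[2-hydroxy-5-methoxy-4,6-bis(methoxymethoxy)phenyl]ethan-1-one
Conditions: H2 (1 atm), 10% Pd/C, EtOAc, rt
Reagents that add atoms: none
Why: Hydrogenolysis cleaves only the benzyl ether, freeing the one phenol (next to the ring C–H) that will become the pyranone oxygen and so fixing the 6-methoxy regiochemistry.

**Chiral side-chain alkene**

Step 7
Reactants: 10 methyl (R)-3-hydroxy-2-methylpropanoate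
Product: 11 methyl (R)-3-(tert-butyldimethylsilyloxy)-2-methylpropanoate
Conditions: TBSCl, imidazole, CH2Cl2, 0 °C → rt
Reagents that add atoms: tert-butyldimethylsilyl chloride CC(C)(C)[Si](C)(C)Cl
Why: Silylation of the primary alcohol gives an ether that is stable to alkyl-metal reagents and hydroxide but falls off in the final acid step; the stereocentre is bought and untouched.

Step 8
Reactants: 11 methyl (R)-3-(tert-butyldimethylsilyloxy)-2-methylpropanoate
Product: 12 (R)-3-(tert-butyldimethylsilyloxy)-2-methylpropanal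
Conditions: DIBAL-H (1.1 equiv), CH2Cl2, −78 °C; MeOH, then aq Rochelle salt; used crude at once
Reagents that add atoms: none
Why: Partial ester reduction stops at the chelated aluminium hemiacetal at −78 °C, and immediate use of the aldehyde avoids epimerisation of the α-stereocentre.

Step 9
Reactants: 12 (R)-3-(tert-butyldimethylsilyloxy)-2-methylpropanal
Product: 13 (S)-tert-butyldimethyl[(2-methylbut-3-en-1-yl)oxy]silane
Conditions: Ph3PCH3Br, n-BuLi, THF, 0 °C; then 12, −78 °C → rt
Reagents that add atoms: methyltriphenylphosphonium bromide C[P+](c1ccccc1)(c1ccccc1)c1ccccc1.[Br-] (CH2 carbon)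
Why: Wittig methylenation with a non-stabilised ylide at low temperature converts the aldehyde to the vinyl group without racemisation; the descriptor changes from R to S only because the CIP priorities change.

**B-ring aldehyde**

Step 10
Reactants: 14 3-bromo-4-hydroxybenzaldehyde
Product: 15 3-bromo-4-hydroxy-5-iodobenzaldehyde
Conditions: NIS (1.05 equiv), AcOH, rt
Reagents that add atoms: N-iodosuccinimide O=C1CCC(=O)N1I
Why: Electrophilic iodination goes to the only free position ortho to the phenol and gives two halogens of different reactivity for sequential couplings.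

Step 11
Reactants: 15 3-bromo-4-hydroxy-5-iodobenzaldehyde
Product: 16 3-bromo-5-iodo-4-(methoxymethoxy)benzaldehyde
Conditions: MOMCl (1.5 equiv), i-Pr2NEt, CH2Cl2, 0 °C → rt
Reagents that add atoms: chloromethyl methyl ether COCCl
Why: MOM protection of the acidic phenol proceeds readily and removes the free OH before the palladium steps and the base-mediated condensation.

Step 12
Reactants: 13 (S)-tert-butyldimethyl[(2-methylbut-3-en-1-yl)oxy]silane; 16 3-bromo-5-iodo-4-(methoxymethoxy)benzaldehyde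
Product: 18 (S)-3-bromo-5-[4-(tert-butyldimethylsilyloxy)-3-methylbutyl]-4-(methoxymethoxy)benzaldehyde, via B-alkyl-9-BBN 17 (not isolated)
Conditions: 13 (1.15 equiv), 9-BBN (1.1 equiv), THF, 0 °C → rt; then 16 (1.0 equiv), PdCl2(dppf) (5 mol%), 3 M aq K3PO4, DMF, rt
Reagents that add atoms: 9-borabicyclo[3.3.1]nonane B1C2CCCC1CCC2 (boron only in 17; no heavy atom stays in 18)
Why: Anti-Markovnikov hydroboration followed by B-alkyl Suzuki–Miyaura coupling reacts at C–I far faster than at C–Br at room temperature, and the slight excess of alkene over 9-BBN leaves no B–H to reduce the aldehyde; the stereocentre is remote and untouched.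

Step 13
Reactants: 18 (S)-3-bromo-5-[4-(tert-butyldimethylsilyloxy)-3-methylbutyl]-4-(methoxymethoxy)benzaldehyde
Product: 19 (S)-3-[4-(tert-butyldimethylsilyloxy)-3-methylbutyl]-4-(methoxymethoxy)-5-(3-methylbut-2-en-1-yl)benzaldehyde
Conditions: tributyl(prenyl)stannane (1.3 equiv), Pd(PPh3)4 (5 mol%), DMF, 90 °C; KF work-up
Reagents that add atoms: tributyl(3-methylbut-2-en-1-yl)stannane CCCC[Sn](CCCC)(CCCC)CC=C(C)C
Why: Stille coupling of the remaining aryl bromide under neutral conditions tolerates the aldehyde, and reductive elimination from the π-prenyl palladium species at the less hindered terminus gives the linear prenyl arene.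

**Fragment union and endgame**

Step 14
Reactants: 9 1-[2-hydroxy-5-methoxy-4,6-bis(methoxymethoxy)phenyl]ethan-1-one; 19 (S)-3-[4-(tert-butyldimethylsilyloxy)-3-methylbutyl]-4-(methoxymethoxy)-5-(3-methylbut-2-en-1-yl)benzaldehyde
Product: 21 (S,E)-3-{3-[4-(tert-butyldimethylsilyloxy)-3-methylbutyl]-4-(methoxymethoxy)-5-(3-methylbut-2-en-1-yl)phenyl}-1-[2-hydroxy-5-methoxy-4,6-bis(methoxymethoxy)phenyl]prop-2-en-1-one, via β-hydroxy ketone 20 (not isolated)
Conditions: KOH (10 equiv, 50% aq), EtOH, 0 °C → rt, 36 h; cold acidification to pH 5–6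
Reagents that add atoms: none
Why: Claisen–Schmidt aldol condensation of the methyl ketone enolate with the non-enolisable, unhindered aldehyde followed by E1cB dehydration gives the E-chalcone, and MOM acetals, the alkyl TBS ether and the prenyl group are all stable to hydroxide.

Step 15
Reactants: 21 the chalcone of step 14
Product: 23 2-{3-[(3S)-4-(tert-butyldimethylsilyloxy)-3-methylbutyl]-4-(methoxymethoxy)-5-(3-methylbut-2-en-1-yl)phenyl}-3-hydroxy-6-methoxy-5,7-bis(methoxymethoxy)-4H-chromen-4-one, via dihydroflavonol 22 (not isolated)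
Conditions: 30% H2O2 (8 equiv), 2 M aq NaOH, MeOH/THF, 0 °C → rt
Reagents that add atoms: hydrogen peroxide OO (3-OH oxygen)
Why: In the Algar–Flynn–Oyamada reaction the 2'-phenoxide closes the ring onto the enone and alkaline peroxide hydroxylates and then dehydrogenates C3; nucleophilic peroxide does not attack the isolated prenyl alkene, and low temperature limits aurone formation.

Step 16
Reactants: 23 the flavonol of step 15
Product: 24 2-{3-[(3S)-4-(tert-butyldimethylsilyloxy)-3-methylbutyl]-4-(methoxymethoxy)-5-(3-methylbut-2-en-1-yl)phenyl}-3,6-dimethoxy-5,7-bis(methoxymethoxy)-4H-chromen-4-one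
Conditions: MeI (2 equiv), K2CO3 (3 equiv), acetone, 50 °C
Reagents that add atoms: iodomethane CI
Why: The 3-OH is the only free hydroxyl in the molecule, so O-methylation of the acidic enol is unambiguous (Williamson etherification).

Step 17
Reactants: 24 the 3-methoxyflavone of step 16
Product: 25 5,7-dihydroxy-2-{4-hydroxy-3-[(3S)-4-hydroxy-3-methylbutyl]-5-(3-methylbut-2-en-1-yl)phenyl}-3,6-dimethoxy-4H-chromen-4-one
Conditions: 3 M aq HCl/MeOH (1:5), THF co-solvent, 40 °C, 3–5 h, monitored and stopped at completion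
Reagents that add atoms: none
Why: Acid-catalysed acetal solvolysis removes the three aryl MOM groups and the primary TBS ether together under conditions mild enough to leave the o-prenylphenol uncyclised and the methyl ethers and stereocentre intact.

**Compound list**
1 | 2-methoxybenzene-1,3-diol | COc1c(O)cccc1O | starting material
2 | 2-methoxy-1,3-bis(methoxymethoxy)benzene | COCOc1cccc(OCOC)c1OC | intermediate
3 | 2-[4-methoxy-3,5-bis(methoxymethoxy)phenyl]-4,4,5,5-tetramethyl-1,3,2-dioxaborolane | COCOc1cc(B2OC(C)(C)C(C)(C)O2)cc(OCOC)c1OC | intermediate (not isolated)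
4 | 4-methoxy-3,5-bis(methoxymethoxy)phenol | COCOc1cc(O)cc(OCOC)c1OC | intermediate
5 | 5-(benzyloxy)-2-methoxy-1,3-bis(methoxymethoxy)benzene | COCOc1cc(OCc2ccccc2)cc(OCOC)c1OC | intermediate
6 | 1-(benzyloxy)-2-bromo-4-methoxy-3,5-bis(methoxymethoxy)benzene | COCOc1cc(OCc2ccccc2)c(Br)c(OCOC)c1OC | intermediate
7 | [2-(benzyloxy)-5-methoxy-4,6-bis(methoxymethoxy)phenyl]lithium | COCOc1cc(OCc2ccccc2)c([Li])c(OCOC)c1OC | intermediate (not isolated)
8 | 1-[2-(benzyloxy)-5-methoxy-4,6-bis(methoxymethoxy)phenyl]ethan-1-one | CC(=O)c1c(OCc2ccccc2)cc(OCOC)c(OC)c1OCOC | intermediate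
9 | 1-[2-hydroxy-5-methoxy-4,6-bis(methoxymethoxy)phenyl]ethan-1-one | CC(=O)c1c(O)cc(OCOC)c(OC)c1OCOC | intermediate
10 | methyl (R)-3-hydroxy-2-methylpropanoate | COC(=O)[C@H](C)CO | starting material
11 | methyl (R)-3-(tert-butyldimethylsilyloxy)-2-methylpropanoate | COC(=O)[C@H](C)CO[Si](C)(C)C(C)(C)C | intermediate
12 | (R)-3-(tert-butyldimethylsilyloxy)-2-methylpropanal | O=C[C@H](C)CO[Si](C)(C)C(C)(C)C | intermediate
13 | (S)-tert-butyldimethyl[(2-methylbut-3-en-1-yl)oxy]silane | C=C[C@H](C)CO[Si](C)(C)C(C)(C)C | intermediate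
14 | 3-bromo-4-hydroxybenzaldehyde | O=Cc1ccc(O)c(Br)c1 | starting material
15 | 3-bromo-4-hydroxy-5-iodobenzaldehyde | O=Cc1cc(Br)c(O)c(I)c1 | intermediate
16 | 3-bromo-5-iodo-4-(methoxymethoxy)benzaldehyde | COCOc1c(Br)cc(C=O)cc1I | intermediate
17 | 9-[(S)-4-(tert-butyldimethylsilyloxy)-3-methylbutyl]-9-borabicyclo[3.3.1]nonane | CC(C)(C)[Si](C)(C)OC[C@@H](C)CCB1C2CCCC1CCC2 | intermediate (not isolated)
18 | (S)-3-bromo-5-[4-(tert-butyldimethylsilyloxy)-3-methylbutyl]-4-(methoxymethoxy)benzaldehyde | COCOc1c(Br)cc(C=O)cc1CC[C@H](C)CO[Si](C)(C)C(C)(C)C | intermediate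
19 | (S)-3-[4-(tert-butyldimethylsilyloxy)-3-methylbutyl]-4-(methoxymethoxy)-5-(3-methylbut-2-en-1-yl)benzaldehyde | COCOc1c(CC=C(C)C)cc(C=O)cc1CC[C@H](C)CO[Si](C)(C)C(C)(C)C | intermediate
20 | aldol adduct: 3-aryl-3-hydroxy-1-[2-hydroxy-5-methoxy-4,6-bis(methoxymethoxy)phenyl]propan-1-one (aryl as in 19; both carbinol epimers) | COCOc1cc(O)c(C(=O)CC(O)c2cc(CC=C(C)C)c(OCOC)c(CC[C@H](C)CO[Si](C)(C)C(C)(C)C)c2)c(OCOC)c1OC | intermediate (not isolated)
21 | (S,E)-3-{3-[4-(tert-butyldimethylsilyloxy)-3-methylbutyl]-4-(methoxymethoxy)-5-(3-methylbut-2-en-1-yl)phenyl}-1-[2-hydroxy-5-methoxy-4,6-bis(methoxymethoxy)phenyl]prop-2-en-1-one | COCOc1cc(O)c(C(=O)/C=C/c2cc(CC=C(C)C)c(OCOC)c(CC[C@H](C)CO[Si](C)(C)C(C)(C)C)c2)c(OCOC)c1OC | intermediate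
22 | 2-aryl-3-hydroxy-6-methoxy-5,7-bis(methoxymethoxy)chroman-4-one (2,3-trans dihydroflavonol; aryl as in 19; mixture at C2/C3) | COCOc1cc2OC(c3cc(CC=C(C)C)c(OCOC)c(CC[C@H](C)CO[Si](C)(C)C(C)(C)C)c3)C(O)C(=O)c2c(OCOC)c1OC | intermediate (not isolated)
23 | 2-{3-[(3S)-4-(tert-butyldimethylsilyloxy)-3-methylbutyl]-4-(methoxymethoxy)-5-(3-methylbut-2-en-1-yl)phenyl}-3-hydroxy-6-methoxy-5,7-bis(methoxymethoxy)-4H-chromen-4-one | COCOc1cc2oc(-c3cc(CC=C(C)C)c(OCOC)c(CC[C@H](C)CO[Si](C)(C)C(C)(C)C)c3)c(O)c(=O)c2c(OCOC)c1OC | intermediate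
24 | 2-{3-[(3S)-4-(tert-butyldimethylsilyloxy)-3-methylbutyl]-4-(methoxymethoxy)-5-(3-methylbut-2-en-1-yl)phenyl}-3,6-dimethoxy-5,7-bis(methoxymethoxy)-4H-chromen-4-one | COCOc1cc2oc(-c3cc(CC=C(C)C)c(OCOC)c(CC[C@H](C)CO[Si](C)(C)C(C)(C)C)c3)c(OC)c(=O)c2c(OCOC)c1OC | intermediate
25 | 5,7-dihydroxy-2-{4-hydroxy-3-[(3S)-4-hydroxy-3-methylbutyl]-5-(3-methylbut-2-en-1-yl)phenyl}-3,6-dimethoxy-4H-chromen-4-one | COc1c(O)cc2oc(-c3cc(CC=C(C)C)c(O)c(CC[C@H](C)CO)c3)c(OC)c(=O)c2c1O | target

**Totals**
Total steps: 17. Longest linear sequence: 10 steps (steps 1–6, then 14–17).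

**Three steps most likely to fail, with fallbacks**

Step 15 (Algar–Flynn–Oyamada). Chalcones with a 6'-alkoxy group can divert to aurones, so the yield may be low. The fallback builds the 3-methoxypyranone by acylating an ω-methoxy ketone instead; it sets out from bromide 6 and aldehyde 19 and comes back to the route at target 25. Bromide 6 is lithiated as in step 5 (aryllithium 7) and quenched with N,2-dimethoxy-N-methylacetamide to give 1-[2-(benzyloxy)-5-methoxy-4,6-bis(methoxymethoxy)phenyl]-2-methoxyethan-1-one F1. Hydrogenolysis (H2, Pd/C, EtOAc) gives 1-[2-hydroxy-5-methoxy-4,6-bis(methoxymethoxy)phenyl]-2-methoxyethan-1-one F2. Aldehyde 19 is oxidised with Ag2O (AgNO3, NaOH, aq EtOH, which spares the alkene) to (S)-3-[4-(tert-butyldimethylsilyloxy)-3-methylbutyl]-4-(methoxymethoxy)-5-(3-methylbut-2-en-1-yl)benzoic acid F3, and this is activated with carbonyldiimidazole to the N-acylimidazole of that acid F4. The dianion of F2 (LiHMDS, 3.2 equiv, THF, −78 °C) is C-acylated by F4 in an intermolecular Claisen-type condensation to give 1-[2-hydroxy-5-methoxy-4,6-bis(methoxymethoxy)phenyl]-2-methoxy-3-aryl-propane-1,3-dione F5, which should sit largely as its 2-hydroxyflavanone hemiketal, closed through the only free phenol. Under the acid conditions of step 17, F5 dehydrates to the 3-methoxyflavone and loses the MOM and TBS groups, giving 25.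

Step 13 (Stille prenylation). The prenyl group may couple partly at its tertiary terminus, giving the reverse-prenyl isomer. The fallback installs the prenyl unit in two steps with no allylic ambiguity; it sets out from bromide 18 and comes back at aldehyde 19. Stille coupling of 18 with allyltributylstannane (Pd(PPh3)4, DMF, 90 °C) gives (S)-3-allyl-5-[4-(tert-butyldimethylsilyloxy)-3-methylbutyl]-4-(methoxymethoxy)benzaldehyde F6. Olefin cross-metathesis of F6 with excess 2-methyl-2-butene (Grubbs second-generation catalyst, CH2Cl2, 40 °C) converts the allyl group into the prenyl group of 19.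

Step 12 (B-alkyl Suzuki coupling). The step must discriminate C–I from C–Br, avoid double coupling and leave the aldehyde unreduced. The fallback makes the same bond by sp–sp2 coupling and then saturates it; it sets out from aldehyde 12 and iodide 16 and comes back at bromide 18. Aldehyde 12 is homologated with the Ohira–Bestmann reagent (dimethyl (1-diazo-2-oxopropyl)phosphonate, K2CO3, MeOH, 0 °C) to (S)-tert-butyldimethyl[(2-methylbut-3-yn-1-yl)oxy]silane F7. Sonogashira coupling of F7 with 16 at the C–I bond (PdCl2(PPh3)2, CuI, Et3N, rt) gives (S)-3-bromo-5-[4-(tert-butyldimethylsilyloxy)-3-methylbut-1-yn-1-yl]-4-(methoxymethoxy)benzaldehyde F8. Diimide reduction of F8 (dipotassium azodicarboxylate, AcOH, MeOH/pyridine, rt, excess) saturates the alkyne without touching the aryl bromide or the aldehyde and gives 18.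

**Further compounds**
F1 | step 15 | 1-[2-(benzyloxy)-5-methoxy-4,6-bis(methoxymethoxy)phenyl]-2-methoxyethan-1-one | COCC(=O)c1c(OCc2ccccc2)cc(OCOC)c(OC)c1OCOC
F2 | step 15 | 1-[2-hydroxy-5-methoxy-4,6-bis(methoxymethoxy)phenyl]-2-methoxyethan-1-one | COCC(=O)c1c(O)cc(OCOC)c(OC)c1OCOC
F3 | step 15 | (S)-3-[4-(tert-butyldimethylsilyloxy)-3-methylbutyl]-4-(methoxymethoxy)-5-(3-methylbut-2-en-1-yl)benzoic acid | COCOc1c(CC=C(C)C)cc(C(=O)O)cc1CC[C@H](C)CO[Si](C)(C)C(C)(C)C
F4 | step 15 | N-acylimidazole of acid F3 | COCOc1c(CC=C(C)C)cc(C(=O)n2ccnc2)cc1CC[C@H](C)CO[Si](C)(C)C(C)(C)C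
F5 | step 15 | 1-[2-hydroxy-5-methoxy-4,6-bis(methoxymethoxy)phenyl]-2-methoxy-3-aryl-propane-1,3-dione (aryl as in 19) | COCOc1cc(O)c(C(=O)C(OC)C(=O)c2cc(CC=C(C)C)c(OCOC)c(CC[C@H](C)CO[Si](C)(C)C(C)(C)C)c2)c(OCOC)c1OC
F6 | step 13 | (S)-3-allyl-5-[4-(tert-butyldimethylsilyloxy)-3-methylbutyl]-4-(methoxymethoxy)benzaldehyde | C=CCc1cc(C=O)cc(CC[C@H](C)CO[Si](C)(C)C(C)(C)C)c1OCOC
F7 | step 12 | (S)-tert-butyldimethyl[(2-methylbut-3-yn-1-yl)oxy]silane | C#C[C@H](C)CO[Si](C)(C)C(C)(C)C
F8 | step 12 | (S)-3-bromo-5-[4-(tert-butyldimethylsilyloxy)-3-methylbut-1-yn-1-yl]-4-(methoxymethoxy)benzaldehyde | COCOc1c(Br)cc(C=O)cc1C#C[C@H](C)CO[Si](C)(C)C(C)(C)C
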